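**Retrosynthetic overview**

1. Target 27 ⇐ hydrolysis of enol δ-lactone 26 ⇐ NHC-catalysed annulation of (E)-hex-2-enal onto C6–H of the bicyclic dione 24 (sets the side-chain centre) ⇐ 23 by loss of a 2-(trimethylsilyl)ethyl group from O5.
2. 23 ⇐ open-chain ester 21 in one pot: base closes ring A (carbocycle C4a–C5–C6–C7–C8–C8a) through the C4a–C8a bond, then quinine closes ring B (dihydropyranone O1–C2–C3–C4–C4a–C8a) through the O1–C2 bond.
3. Enabling feature: C8a is a carboxyl carbon on the quaternary, non-enolisable C8 and sits 1,6 to C4a, the carbon between the C4 tigloyl ketone and the C5 enol-ether carbon. After closure the C8a enol oxygen is the only free oxygen next to the tigloyl C2=C3 bond, and C8 prevents aromatisation.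
4. 21 ⇐ γ-acylation of the dienolate of enol ether 19 (propyne + tigloyl chloride + Me3SiCH2CH2OH) with the chloride of half-ester 14; 14 ⇐ phase-transfer prenylation of lavandulylmalonate 11 (C8 centre) ⇐ (S)-lavandulyl iodide 7 (Evans alkylation).
5. Ring order: ring A, then ring B (same operation), then a transient lactone ring that is formed in step 14 and opened in step 15.

Key step: step 12

Remark (assumption): chromane numbering (O1, C2, C3, C4, C4a, C5–C8, C8a) is used for the core; the sense of induction of the chiral catalysts in steps 7 and 12 is assigned by analogy with simpler substrates, and each catalyst is available as its antipode or pseudo-enantiomer; in step 14 the catalyst enantiomer (both are available) is chosen to deliver 26.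

**Step 1**
Reactants: 1 (4S)-4-benzyl-1,3-oxazolidin-2-one; 2 3-methylbut-2-enoyl chloride
Product: 3 N-(3-methylbut-2-enoyl) oxazolidinone
Conditions: n-BuLi, THF, −78 °C; then 2, −78 → 0 °C
Reagents that add atoms: none
Why: N-acylation of the lithiated Evans auxiliary by the acid chloride; no stereocentre is formed.

**Step 2**
Reactants: 3 N-(3-methylbut-2-enoyl) oxazolidinone; 4 prenyl bromide
Product: 5 α-prenylated β,γ-unsaturated imide
Conditions: NaN(SiMe3)2, THF, −78 °C; 4, −78 → −40 °C; cold NH4Cl quench
Reagents that add atoms: none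
Why: Evans asymmetric alkylation of the chelated (Z)-dienolate at its α-carbon (deconjugative α-alkylation); prenyl bromide should enter on the face away from the benzyl group, setting the (S) centre of the lavandulyl skeleton.

**Step 3**
Reactants: 5 α-prenylated imide
Product: 6 (S)-lavandulol
Conditions: LiBH4, MeOH (1 equiv), Et2O, 0 °C
Reagents that add atoms: none
Why: Reductive cleavage of the N-acyl oxazolidinone gives the primary alcohol and returns the auxiliary; the α-centre is not touched.

**Step 4**
Reactants: 6 (S)-lavandulol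
Product: 7 (S)-lavandulyl iodide
Conditions: PPh3, I2, imidazole, CH2Cl2, 0 °C
Reagents that add atoms: iodine, II
Why: Appel-type iodination of a primary alcohol under neutral conditions; the stereocentre is β to the reacting carbon and is unaffected.

**Step 5**
Reactants: 8 3-tert-butoxy-3-oxopropanoic acid; 9 2,2-diphenylethanol
Product: 10 tert-butyl 2,2-diphenylethyl malonate
Conditions: DCC, DMAP (cat.), CH2Cl2, 0 °C → rt
Reagents that add atoms: none
Why: Steglich esterification gives the unsymmetrical malonate whose two ester groups are later distinguished by the phase-transfer catalyst and by acid lability.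

**Step 6**
Reactants: 10 tert-butyl 2,2-diphenylethyl malonate; 7 (S)-lavandulyl iodide
Product: 11 lavandulylmalonate (both C2 epimers)
Conditions: NaH, DMF, 0 → 50 °C
Reagents that add atoms: none
Why: Malonate alkylation (SN2) by the primary iodide; the new malonate CH centre is uncontrolled, which does not matter because it is re-enolised in step 7.

**Step 7**
Reactants: 11 lavandulylmalonate; 4 prenyl bromide
Product: 12 quaternary dialkylmalonate
Conditions: (S,S)-N-spiro bis(binaphthyl)ammonium bromide bearing 3,4,5-trifluorophenyl groups (5 mol%), 50% aq. KOH, toluene, −40 °C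
Reagents that add atoms: none
Why: Enantioselective phase-transfer α-alkylation of a mixed tert-butyl/2,2-diphenylethyl α-alkylmalonate; both epimers of 11 give one enolate, and the chiral ammonium ion pair should expose one enolate face to prenyl bromide, setting the quaternary centre (C8 of the target, R).

**Step 8**
Reactants: 12 quaternary dialkylmalonate
Product: 14 half-ester acid, via trimethylsilyl ester 13 (not isolated)
Conditions: Me3SiOTf, 2,6-lutidine, CH2Cl2, 0 °C; then aq. citric acid, THF, rt
Reagents that add atoms: none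
Why: Silyl triflate-mediated cleavage of the tert-butyl ester (loss of isobutene) under buffered conditions that spare the trisubstituted alkenes and the primary ester; the quaternary centre cannot epimerise.

**Step 9**
Reactants: 15 (E)-2-methylbut-2-enoyl chloride (tigloyl chloride); 16 propyne
Product: 17 cross-conjugated ynone
Conditions: PdCl2(PPh3)2 (2 mol%), CuI (4 mol%), Et3N, THF, 0 °C → rt
Reagents that add atoms: none
Why: Acyl Sonogashira coupling of a terminal alkyne with an acid chloride gives the ynone with the (E)-enone geometry retained.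

**Step 10**
Reactants: 17 ynone; 18 2-(trimethylsilyl)ethanol
Product: 19 (E)-β-alkoxy enone
Conditions: PBu3 (10 mol%), CH2Cl2, 0 °C → rt
Reagents that add atoms: none
Why: Phosphine-catalysed conjugate addition of an alcohol to an ynone, which is far more electrophilic than the α,β-disubstituted enone; it gives the (E)-β-alkoxy enone and fixes the ether oxygen on the future C5.

**Step 11**
Reactants: 14 half-ester acid; 19 (E)-β-alkoxy enone
Product: 21 open-chain keto ester, via acid chloride 20 (not isolated)
Conditions: 14, 1-chloro-N,N,2-trimethylprop-1-en-1-amine, CH2Cl2, 0 °C → rt, evaporate; 19 (2.2 equiv), LiN(i-Pr)2 (2.2 equiv), THF, −78 °C; add 20, −78 °C; AcOH, −78 °C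
Reagents that add atoms: none
Why: γ-Acylation of the lithium dienolate of a β-alkoxy enone (a 1-oxido-3-alkoxy diene, nucleophilic at its terminal carbon) by the acid chloride; the second equivalent of dienolate takes up the acidic C6–H of the product, the cold quench prevents premature ring closure, and no stereocentre is formed or disturbed.

**Step 12**
Reactants: 21 open-chain keto ester
Product: 23 bicyclic enol ether, via tigloyl enol 22 (not isolated)
Conditions: LiN(SiMe3)2 (1.3 equiv), THF, −78 → 0 °C; AcOH (1.5 equiv), −78 °C; solvent change to PhCl; (−)-quinine (30 mol%), 10 °C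
Reagents that add atoms: none
Why: Proposed new method: deprotonation at C6 gives a vinylogous β-diketonate whose C4a terminus attacks the C8a ester carbonyl (intramolecular Claisen/Dieckmann acyl substitution, loss of 2,2-diphenylethoxide) to give the lithium enolate of 22, held as an O8a–Li–O4 chelate until acetic acid frees the enol; quinine then deprotonates O8a–H, the ion pair adds to C2 of the tigloyl group and the quinuclidinium N–H protonates C3. The closest known reactions are the base-induced Claisen cyclisation of polyketo esters to acylphloroglucinol-type triketones and the quinine-catalysed intramolecular oxa-Michael addition of o-tigloylphenols to cis-2,3-dimethylchroman-4-ones; new here are their union in one pot and a non-aromatic enol of a cyclic β-tricarbonyl as the nucleophile. Ring A closes 6-(enolexo)-exo-trig at the ester carbon and ring B closes 6-endo-trig at the enone β-carbon. C2 (R) should be set by the alkaloid, which selects the enone face in the ion pair as with the phenol substrates, and C3 (S, cis) by kinetic protonation of the cyclic enol on the face away from the C2 methyl; C8 and the lavandulyl centre are not enolisable and are carried through. The step needs C- over O-acylation and C4a over C6 attack (C6 would give a four-membered ring, O-attack an eight-membered one), O8a over O5 in the conjugate addition (O5 is blocked as its silylethyl ether and C8 cannot let the ring aromatise), and catalysed over background closure (the lithium chelate and low temperature keep the enone turned away from O8a before the quench). The competing C6→C2 closure of the trienolate is disfavoured by the α,β-disubstituted enone terminus and, unlike the acyl substitution, is reversible.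

**Step 13**
Reactants: 23 bicyclic enol ether
Product: 24 5-hydroxy bicyclic dione
Conditions: Bu4NF (1.5 equiv), AcOH (1.5 equiv), THF, 0 °C
Reagents that add atoms: none
Why: Fluoride-induced β-elimination of the 2-(trimethylsilyl)ethyl group from a vinylogous ester oxygen (as for 2-silylethyl esters), buffered with acetic acid so that the cis-chromanone should not epimerise.

**Step 14**
Reactants: 24 5-hydroxy bicyclic dione; 25 (E)-hex-2-enal
Product: 26 tricyclic enol δ-lactone
Conditions: cis-2-mesityl-5a,10b-dihydro-4H,6H-indeno[2,1-b][1,2,4]triazolo[4,3-d][1,4]oxazin-2-ium chloride (10 mol%, enantiomer giving the (R) propyl-bearing centre), 3,3',5,5'-tetra-tert-butyldiphenoquinone (1.2 equiv), i-Pr2NEt (1.2 equiv), 4 Å MS, toluene, rt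
Reagents that add atoms: none
Why: Oxidative NHC-catalysed annulation of an enal with an enolised cyclic 1,3-dicarbonyl (conjugate addition of C6 to the α,β-unsaturated acyl azolium, then O-acylation); the chiral triazolylidene should control the face of the acyl azolium and set the propyl-bearing centre (R), and lactonisation through either flanking oxygen leads to the same acid in step 15.

**Step 15**
Reactants: 26 tricyclic enol δ-lactone
Product: 27 target acid CNP0266113.2
Conditions: LiOH (2.5 equiv), THF/H2O, 0 °C; then 0.5 M HCl to pH 3, 0 °C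
Reagents that add atoms: lithium hydroxide (aqueous), [Li+].[OH-]
Why: Saponification of an enol ester, a very reactive acyl donor, at 0 °C; the substrate is held as its vinylogous carboxylate, which should suppress enolisation at C3 and retro-oxa-Michael opening, so no stereocentre is touched.

**Compound list**

1 | (4S)-4-benzyl-1,3-oxazolidin-2-one | O=C1OC[C@H](Cc2ccccc2)N1 | starting material
2 | 3-methylbut-2-enoyl chloride | CC(C)=CC(=O)Cl | starting material
3 | (4S)-4-benzyl-3-(3-methylbut-2-enoyl)-1,3-oxazolidin-2-one | CC(C)=CC(=O)N1[C@@H](Cc2ccccc2)COC1=O | intermediate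
4 | 1-bromo-3-methylbut-2-ene (prenyl bromide) | CC(C)=CCBr | starting material
5 | (4S)-4-benzyl-3-[(2S)-5-methyl-2-(prop-1-en-2-yl)hex-4-enoyl]-1,3-oxazolidin-2-one | C=C(C)[C@H](CC=C(C)C)C(=O)N1[C@@H](Cc2ccccc2)COC1=O | intermediate
6 | (2S)-5-methyl-2-(prop-1-en-2-yl)hex-4-en-1-ol ((S)-lavandulol) | C=C(C)[C@H](CC=C(C)C)CO | intermediate
7 | (3S)-3-(iodomethyl)-2,6-dimethylhepta-1,5-diene ((S)-lavandulyl iodide) | C=C(C)[C@H](CC=C(C)C)CI | intermediate
8 | 3-tert-butoxy-3-oxopropanoic acid | CC(C)(C)OC(=O)CC(=O)O | starting material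
9 | 2,2-diphenylethanol | OCC(c1ccccc1)c1ccccc1 | starting material
10 | tert-butyl 2,2-diphenylethyl propanedioate | CC(C)(C)OC(=O)CC(=O)OCC(c1ccccc1)c1ccccc1 | intermediate
11 | tert-butyl 2,2-diphenylethyl 2-[(2R)-5-methyl-2-(prop-1-en-2-yl)hex-4-en-1-yl]propanedioate (both C2 epimers) | C=C(C)[C@H](CC=C(C)C)CC(C(=O)OCC(c1ccccc1)c1ccccc1)C(=O)OC(C)(C)C | intermediate
12 | tert-butyl 2,2-diphenylethyl (2R)-2-(3-methylbut-2-en-1-yl)-2-[(2R)-5-methyl-2-(prop-1-en-2-yl)hex-4-en-1-yl]propanedioate | C=C(C)[C@H](CC=C(C)C)C[C@@](C(=O)OCC(c1ccccc1)c1ccccc1)(CC=C(C)C)C(=O)OC(C)(C)C | intermediate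
13 | 2,2-diphenylethyl trimethylsilyl (2R)-2-(3-methylbut-2-en-1-yl)-2-[(2R)-5-methyl-2-(prop-1-en-2-yl)hex-4-en-1-yl]propanedioate (formed in the flask) | C=C(C)[C@H](CC=C(C)C)C[C@@](C(=O)OCC(c1ccccc1)c1ccccc1)(CC=C(C)C)C(=O)O[Si](C)(C)C | intermediate
14 | (2S)-3-(2,2-diphenylethoxy)-2-(3-methylbut-2-en-1-yl)-2-[(2R)-5-methyl-2-(prop-1-en-2-yl)hex-4-en-1-yl]-3-oxopropanoic acid | C=C(C)[C@H](CC=C(C)C)C[C@@](C(=O)OCC(c1ccccc1)c1ccccc1)(CC=C(C)C)C(=O)O | intermediate
15 | (2E)-2-methylbut-2-enoyl chloride (tigloyl chloride) | C/C=C(\C)C(=O)Cl | starting material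
16 | propyne | CC#C | starting material
17 | (5E)-5-methylhept-5-en-2-yn-4-one | CC#CC(=O)/C(C)=C/C | intermediate
18 | 2-(trimethylsilyl)ethanol | C[Si](C)(C)CCO | starting material
19 | (2E,5E)-5-methyl-2-[2-(trimethylsilyl)ethoxy]hepta-2,5-dien-4-one | C/C(OCC[Si](C)(C)C)=C\C(=O)/C(C)=C/C | intermediate
20 | 2,2-diphenylethyl (2R)-3-chloro-2-(3-methylbut-2-en-1-yl)-2-[(2R)-5-methyl-2-(prop-1-en-2-yl)hex-4-en-1-yl]-3-oxopropanoate (formed in the flask) | C=C(C)[C@H](CC=C(C)C)C[C@@](C(=O)OCC(c1ccccc1)c1ccccc1)(CC=C(C)C)C(=O)Cl | intermediate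
21 | 2,2-diphenylethyl (2S,5E,8E)-8-methyl-2-(3-methylbut-2-en-1-yl)-2-[(2R)-5-methyl-2-(prop-1-en-2-yl)hex-4-en-1-yl]-3,7-dioxo-5-[2-(trimethylsilyl)ethoxy]deca-5,8-dienoate | C=C(C)[C@H](CC=C(C)C)C[C@@](C(=O)OCC(c1ccccc1)c1ccccc1)(CC=C(C)C)C(=O)C/C(OCC[Si](C)(C)C)=C\C(=O)/C(C)=C/C | intermediate
22 | (6R)-5-hydroxy-4-[(2E)-2-methylbut-2-enoyl]-6-(3-methylbut-2-en-1-yl)-6-[(2R)-5-methyl-2-(prop-1-en-2-yl)hex-4-en-1-yl]-3-[2-(trimethylsilyl)ethoxy]cyclohexa-2,4-dien-1-one (formed in the flask) | C=C(C)[C@H](CC=C(C)C)C[C@@]1(CC=C(C)C)C(=O)C=C(OCC[Si](C)(C)C)C(C(=O)/C(C)=C/C)=C1O | intermediate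
23 | (2R,3S,8R)-2,3-dimethyl-8-(3-methylbut-2-en-1-yl)-8-[(2R)-5-methyl-2-(prop-1-en-2-yl)hex-4-en-1-yl]-5-[2-(trimethylsilyl)ethoxy]-2,3-dihydro-4H-chromene-4,7(8H)-dione | C=C(C)[C@H](CC=C(C)C)C[C@@]1(CC=C(C)C)C(=O)C=C(OCC[Si](C)(C)C)C2=C1O[C@H](C)[C@H](C)C2=O | intermediate
24 | (2R,3S,8R)-5-hydroxy-2,3-dimethyl-8-(3-methylbut-2-en-1-yl)-8-[(2R)-5-methyl-2-(prop-1-en-2-yl)hex-4-en-1-yl]-2,3-dihydro-4H-chromene-4,7(8H)-dione | C=C(C)[C@H](CC=C(C)C)C[C@@]1(CC=C(C)C)C(=O)C=C(O)C2=C1O[C@H](C)[C@H](C)C2=O | intermediate
25 | (2E)-hex-2-enal | CCC/C=C/C=O | starting material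
26 | enol δ-lactone of 27: O5 acylated by the side-chain carboxyl to give a (4R)-4-propyl-3,4-dihydropyran-2-one ring fused at C5–C6; chromane centres 2R,3S,8R; lavandulyl centre R | C=C(C)[C@H](CC=C(C)C)C[C@@]1(CC=C(C)C)C(=O)C3=C(OC(=O)C[C@H]3CCC)C2=C1O[C@H](C)[C@H](C)C2=O | intermediate
27 | (3R)-3-[(2R,3S,8R)-5-hydroxy-2,3-dimethyl-8-(3-methylbut-2-en-1-yl)-8-[(2R)-5-methyl-2-(prop-1-en-2-yl)hex-4-en-1-yl]-4,7-dioxo-3,4,7,8-tetrahydro-2H-chromen-6-yl]hexanoic acid (CNP0266113.2) | C=C(C)[C@H](CC=C(C)C)C[C@@]1(CC=C(C)C)C(=O)C([C@H](CCC)CC(=O)O)=C(O)C2=C1O[C@H](C)[C@H](C)C2=O | target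

**Step count and risks**

Total step count: 15. Longest linear sequence: 12 steps (steps 1–4, 6–8, 11–15).

Steps most likely to fail:

1. Step 12 (proposed new method). The alkaloid-mediated conjugate addition may show poor facial or cis/trans selectivity with a non-aromatic enol, or ring B may close without the catalyst before quinine is added. The fallback sets out from 21 and returns at 23. 21 is ring-closed with LiN(SiMe3)2 alone and the enol 22 is isolated after the acetic acid quench. Ring B is then closed with the achiral base K2CO3 in butan-2-one at 40 °C, the standard conditions for tigloylphenols, to give the mixture of C2/C3 stereoisomers of the bicyclic enol ether F1. The (2R,3S) isomer 23 is separated by chromatography, and the other isomers are returned to K2CO3, where retro-oxa-Michael opening and re-closure should re-equilibrate them.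

2. Step 11. Acylation may occur on oxygen or at the α-carbon of the dienolate, or attack at the neopentyl-type acid chloride may be too slow. The fallback sets out from 14 and returns at 21. Chloride 20, made as before, is reduced with LiAlH(OtBu)3 in THF at −78 °C to the aldehyde ester F2. The lithium dienolate of 19 adds to it through its γ-carbon (vinylogous aldol addition, an aldehyde being a far less hindered electrophile) to give the β-hydroxy ketone F3 as a mixture of carbinol epimers. Dess–Martin periodinane in CH2Cl2 then oxidises the carbinol to give 21.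

3. Step 7. Enolate face selectivity may be lost because the α-substituent is much larger than those on which this catalyst type is known to work, and the lavandulyl centre may be mismatched. The fallback sets out from 11 and returns at 12. 11 is prenylated without a chiral catalyst (NaH, 4, DMF, 0 °C) to the mixture of C2 epimers F4. These are diastereomers because of the lavandulyl centre, and the (2R) epimer 12 is separated by preparative HPLC.

**Further compounds**

F1 | step 12 | (8R)-2,3-dimethyl-8-(3-methylbut-2-en-1-yl)-8-[(2R)-5-methyl-2-(prop-1-en-2-yl)hex-4-en-1-yl]-5-[2-(trimethylsilyl)ethoxy]-2,3-dihydro-4H-chromene-4,7(8H)-dione, mixture of C2/C3 stereoisomers | C=C(C)[C@H](CC=C(C)C)C[C@@]1(CC=C(C)C)C(=O)C=C(OCC[Si](C)(C)C)C2=C1OC(C)C(C)C2=O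
F2 | step 11 | 2,2-diphenylethyl (2S)-2-(3-methylbut-2-en-1-yl)-2-[(2R)-5-methyl-2-(prop-1-en-2-yl)hex-4-en-1-yl]-3-oxopropanoate | C=C(C)[C@H](CC=C(C)C)C[C@@](C(=O)OCC(c1ccccc1)c1ccccc1)(CC=C(C)C)C=O
F3 | step 11 | 2,2-diphenylethyl (2S,5E,8E)-3-hydroxy-8-methyl-2-(3-methylbut-2-en-1-yl)-2-[(2R)-5-methyl-2-(prop-1-en-2-yl)hex-4-en-1-yl]-7-oxo-5-[2-(trimethylsilyl)ethoxy]deca-5,8-dienoate, both C3 epimers | C=C(C)[C@H](CC=C(C)C)C[C@@](C(=O)OCC(c1ccccc1)c1ccccc1)(CC=C(C)C)C(O)C/C(OCC[Si](C)(C)C)=C\C(=O)/C(C)=C/C
F4 | step 7 | tert-butyl 2,2-diphenylethyl 2-(3-methylbut-2-en-1-yl)-2-[(2R)-5-methyl-2-(prop-1-en-2-yl)hex-4-en-1-yl]propanedioate, both C2 epimers | C=C(C)[C@H](CC=C(C)C)CC(CC=C(C)C)(C(=O)OCC(c1ccccc1)c1ccccc1)C(=O)OC(C)(C)C
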